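**Retrosynthetic overview**
- The only disconnection is the ester O–CH2 bond. It leads back to 4-(2-hydroxyethyl)phenol (tyrosol, 1) as the carbon electrophile and docosanoic acid (2) as the oxygen nucleophile, both bought.
- Forward: 1 + 2 give the catalyst-bound alkoxyphosphonium docosanoate 3 (not isolated), which collapses to target 4. Water is the only co-product and the phenol stays unprotected.
- No ring is formed (the benzene ring comes with 1) and there is no stereocentre to set.

Assumption: the target is achiral (no stereocentre, no double-bond geometry), so "single enantiomer" means the compound as drawn; the catalyst (2-hydroxybenzyl)diphenylphosphine oxide, O=P(Cc1ccccc1O)(c1ccccc1)c1ccccc1, is taken as purchasable.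

**Step 1**
Reactants: 1 4-(2-hydroxyethyl)phenol (tyrosol); 2 docosanoic acid (behenic acid)
Product: 4 2-(4-hydroxyphenyl)ethyl docosanoate, via alkoxyphosphonium docosanoate 3 (not isolated)
Conditions: 1 (1.0 equiv), 2 (1.1 equiv), (2-hydroxybenzyl)diphenylphosphine oxide (15 mol%), o-xylene (0.3 M), reflux (144 °C), Dean–Stark trap with 4 Å MS, 24–48 h
Reagents that add atoms: none
Why: Proposed new method: phosphine-oxide-catalysed, redox-neutral dehydrative O-alkylation of an unactivated fatty acid by a phenol-bearing primary alcohol. The P=O group and the catalyst's own ortho-phenol arm cyclodehydrate (2 as proton source, water removed azeotropically) to a 1,2-benzoxaphospholium/acyloxyphosphorane; the primary aliphatic OH of 1 opens it to alkoxyphosphonium docosanoate 3; the carboxylate then attacks the unhindered O–CH2 carbon (SN2), forming the ester C–O bond and returning the phosphine oxide. The phenol of 1 cannot be displaced at sp2 carbon and is about 5 pKa units too weak to compete with 2 as pronucleophile, so it needs no protection; no stereocentre is formed. The closest known reaction type is the phosphine-oxide-catalysed (catalytic Mitsunobu-type) esterification of alcohols, which to my knowledge has been shown only with strongly acidic pronucleophiles such as nitrobenzoic acids, not with a fatty acid of pKa about 4.8 or a free-phenol alcohol. The hotter solvent, higher loading and the more nucleophilic aliphatic carboxylate on a primary carbon are what the extension relies on.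

**Compound list**
1 | 4-(2-hydroxyethyl)phenol (tyrosol) | OCCc1ccc(O)cc1 | starting material
2 | docosanoic acid (behenic acid) | CCCCCCCCCCCCCCCCCCCCCC(=O)O | starting material
3 | [2-(4-hydroxyphenyl)ethoxy][(2-hydroxyphenyl)methyl]diphenylphosphonium docosanoate (catalyst-bound ion pair) | CCCCCCCCCCCCCCCCCCCCCC(=O)[O-].Oc1ccc(CCO[P+](Cc2ccccc2O)(c2ccccc2)c2ccccc2)cc1 | intermediate
4 | 2-(4-hydroxyphenyl)ethyl docosanoate (achiral) | CCCCCCCCCCCCCCCCCCCCCC(=O)OCCc1ccc(O)cc1 | target

**Total step count:** 1
**Longest linear sequence:** 1 step

**Steps most likely to fail**
The route has a single step, so step 1 (the proposed new step) is the only one that can be ranked.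

Step 1 has three main risks:
- **Catalyst activation:** acid 2 may be too weak to drive the cyclodehydration of the catalyst, so turnover stalls.
- **Side reactions at 144 °C:** the alkoxyphosphonium 3 may be O-alkylated by a phenol (ether oligomers of 1) or may eliminate to 4-vinylphenol.
- **Isolation:** the waxy product must be separated from excess 2 and the polar catalyst (silica plug, then crystallisation from ethanol).

Aryl-assisted ionisation of 3 and the slow uncatalysed thermal condensation of 1 with 2 both give the same ester 4, so neither can produce an isomer.

Fallback for step 1 (known chemistry, different approach: an activated acyl donor and enzymatic acyl transfer, forming the acyl C–O bond instead of the alkyl C–O bond). It sets out from 2. Acid 2 is converted by Pd(OAc)2/KOH-catalysed transvinylation in excess vinyl acetate (THF co-solvent, 40 °C) into vinyl docosanoate F1. F1 (1.2 equiv) is then used to acylate 1 with immobilised Candida antarctica lipase B in 2-methyl-2-butanol at 55 °C. The lipase acylates only the primary aliphatic hydroxyl and leaves the phenol free, and the enol released tautomerises to volatile acetaldehyde, so the transfer is irreversible. The fallback comes back to the route at 4.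

**Further compounds**
F1 | step 1 | vinyl docosanoate | CCCCCCCCCCCCCCCCCCCCCC(=O)OC=C
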